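**Two questions.** Two questions stood on the amber flask, the very flask already followed for 8.00 min, and I reckoned the first, its X.

- amber: L 0.16 M; J 63 mM (held); the very flask that is asked about, followed so far
- flask: L 0.16 M; J 63 mM (held); time 40 min

- amber (time / min: X / %, L / %): 0.667: 3.5, 53.5; 2.00: 10.6, 21.8; 4.00: 15.0, 6.8; 6.00: 17.8, 1.8; 8.00: 17.9, 1.3

(readings scatter by 0.5 percentage points)

- in percentages every species weighs as the L in it: one Z counts as two
- at the start none of Q is dissolved
- the earlier runs were read with a standard deviation of 0.5 percentage points
- on the list of suspects stand: J <-> Q; L + Q -> X; X <-> E; 2 L -> Z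

1. X at 40 min, in percent of the L charged
2. concentration of Q in solution at 40 min, in percent of saturation

**Bench rule.** At the bench I read a flat curve as finished. In the amber flask X read 17.8% and then 17.9%, so the rule said 17.9% at 40 min. But in the amber flask the rule stops where L is not small beside X. That ratio, L over X, was 0.453 at 4.00 min, and X rose afterwards; at 8.00 min it was lower, 0.0726, though not zero.

**Late yield.** So I divided X gained by L lost between 4.00 min and 8.00 min, and time dropped out. This late yield, a selectivity in the usual term, came to 0.527 X per L lost. The 1.3% of L still read in the amber flask should therefore bring 0.69 percentage points more, beside a scatter of 0.5 points. I expected 18.6%.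

**The forecast.** The forecast gave 17.3% for X and 99.5% of saturation for [Q], saying “with nothing consuming it Q reaches saturation”. Its X stood lower than mine.

**The result.** The flask gave 18.2% of X and 100% of saturation.

    J ⇌ Q, rate k1*(csat - [Q]) (kL = 0.0150 /s)
    L + Q → X (k = 0.150 /M/s)
    X ⇌ E (K = 0.940, k = 0.0560 /s)
    2 L → Z (k = 0.0570 /M/s)

The passing of 2 L into Z reached the midpoint of its turnover at 0.450 min, and L + Q into X reached its own at 1.97 min, with [Q] at 82.5% of saturation by 4.00 min. In the flask L stood at 7.23% at 4.00 min and 0% at 20.0 min, when X stood at 18.2%. The late yield of 0.527 had put this flask 0.40 points above its result. A second flask with the same charge, stopped at 25 min with L at 0%, for which the late yield gave the same 18.6%, held 18.2% of X.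

The runs come from a simulation with made-up constants; the scatter is artificial.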